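**Strategy**

The route rests on opening the dihydropyran ring of the spirochroman (O1–C2–C3–C4–C4a–C8a) at C4–C4a and O1–C2. This exposes C4a and O1 as the carbon and oxygen termini of an enolized 1,3-dicarbonyl unit hidden in the phloroglucinol ring, and C4–C3–C2 as an enal whose β-carbon is C2 of the pinane. A formal [3+3] annulation (Knoevenagel condensation, then oxa-6π electrocyclization) of isovalerylphloroglucinol with nopinylideneacetaldehyde, made from (+)-nopinone, should forge both bonds, the pyran ring and the spiro stereocentre in one operation. The precursor is a flat o-quinone methide; the gem-dimethyl bridge directs O1 to the opposite face of C2. Hydrogenation of C3=C4 and formylation of C8, the last free ring position, finish the synthesis.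

Key step: step 4

Assumption: nitrile 3 and enal 5 are carried on as E/Z mixtures (E isomers drawn), because both alkene geometries feed the same iminium/o-quinone methide manifold in step 4 and lead to the same spiro centre.

**Route**

Step 1
Reactants: 1 (+)-nopinone, (1R,5S)-6,6-dimethylbicyclo[3.1.1]heptan-2-one; 2 diethyl (cyanomethyl)phosphonate
Product: 3 (E)-2-[(1R,5S)-6,6-dimethylbicyclo[3.1.1]heptan-2-ylidene]acetonitrile
Conditions: NaH, THF, 0 °C → rt (reflux if slow)
Reagents that add atoms: none
Why: Horner–Wadsworth–Emmons olefination, in which the small cyanomethylphosphonate anion should add to the ketone faster than it enolizes it and syn-elimination of diethyl phosphate gives the trisubstituted alkene, the two bridgehead stereocentres being untouched.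

Step 2
Reactants: 3 (E)-2-[(1R,5S)-6,6-dimethylbicyclo[3.1.1]heptan-2-ylidene]acetonitrile
Product: 5 (E)-2-[(1R,5S)-6,6-dimethylbicyclo[3.1.1]heptan-2-ylidene]acetaldehyde, via aluminium aldiminate 4 (not isolated)
Conditions: iBu2AlH (1.2 equiv), toluene, −78 °C; then 1 M aq. HCl, 0 °C
Reagents that add atoms: water, O
Why: Partial nitrile reduction with one hydride equivalent should stop at the aluminium aldiminate 4 at low temperature, 1,2-addition being favoured over conjugate addition at the fully substituted β-carbon, and cold dilute acid hydrolyses 4 to the enal.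

Step 3
Reactants: 6 phloroglucinol (benzene-1,3,5-triol); 7 isovaleryl chloride (3-methylbutanoyl chloride)
Product: 8 3-methyl-1-(2,4,6-trihydroxyphenyl)butan-1-one (isovalerylphloroglucinol)
Conditions: AlCl3 (4 equiv), PhNO2/CH2Cl2, rt → 60 °C; then ice/aq. HCl
Reagents that add atoms: none
Why: Friedel–Crafts C-acylation of a very electron-rich arene whose three ring positions are equivalent, the first acyl group deactivating the ring so that monoacylation should predominate with one equivalent of 7.

Step 4
Reactants: 8 3-methyl-1-(2,4,6-trihydroxyphenyl)butan-1-one (1.5 equiv); 5 (E)-2-[(1R,5S)-6,6-dimethylbicyclo[3.1.1]heptan-2-ylidene]acetaldehyde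
Product: 10 1-[(2R,1'R,5'S)-5,7-dihydroxy-6',6'-dimethylspiro[chromene-2,2'-bicyclo[3.1.1]heptan]-6-yl]-3-methylbutan-1-one, via o-quinone methide 9 (not isolated)
Conditions: ethylenediammonium diacetate (20 mol%), toluene, 90 °C
Reagents that add atoms: none
Why: Ethylenediammonium diacetate converts enal 5 into a conjugated iminium ion that is attacked at its carbonyl carbon by C3 of the vinylogous acid 8 (Knoevenagel/Mannich condensation, forming C4–C4a), and loss of the amine unveils the 1-oxatriene (o-quinone methide) 9, which closes by a thermal disrotatory oxa-6π electrocyclization that forms O1–C2. The closest known reaction type is the formal [3+3] chromene annulation of phloroglucinols, resorcinols and 1,3-diones with β,β-disubstituted enals such as citral or prenal. The only ring closed is the 2H-pyran ring, by 6π electrocyclization of oxygen onto C2. The spiro centre C2 is set under substrate control: oxygen should bond to the exocyclic alkene carbon from the face opposite the gem-dimethyl bridge C6' of the pinane, the face also taken by reagents adding to β-pinene and nopinone, so both alkene geometries of 5 converge on one epimer. The step needs ring closure through the hydroxyl para to the isovaleryl group rather than through an ortho hydroxyl; the para hydroxyl is the most acidic and is never tied up in the hydrogen bond to the ketone, which should favour that closure but does not guarantee it, and the excess of 8 suppresses a second annulation at C8.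

Step 5
Reactants: 10 1-[(2R,1'R,5'S)-5,7-dihydroxy-6',6'-dimethylspiro[chromene-2,2'-bicyclo[3.1.1]heptan]-6-yl]-3-methylbutan-1-one
Product: 11 1-[(2R,1'R,5'S)-5,7-dihydroxy-6',6'-dimethyl-3,4-dihydrospiro[chromene-2,2'-bicyclo[3.1.1]heptan]-6-yl]-3-methylbutan-1-one
Conditions: H2 (1 atm), 10% Pd/C, EtOAc, rt
Reagents that add atoms: none
Why: Heterogeneous catalytic hydrogenation of the cis-disubstituted styrenyl C3=C4 bond, under which the hydrogen-bonded aryl ketone, the cyclobutane and the tertiary ether should be inert and no stereocentre is formed (C3 and C4 become CH2).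

Step 6
Reactants: 11 1-[(2R,1'R,5'S)-5,7-dihydroxy-6',6'-dimethyl-3,4-dihydrospiro[chromene-2,2'-bicyclo[3.1.1]heptan]-6-yl]-3-methylbutan-1-one
Product: 13 euglobal G3, via aryl iminium chloride 12 (not isolated)
Conditions: POCl3 (1.2 equiv), DMF (3 equiv), EtOAc, 0 °C → rt; then H2O, rt → 50 °C
Reagents that add atoms: DMF, CN(C)C=O; water, O
Why: Vilsmeier–Haack formylation, in which the chloroiminium ion should attack C8, the only unsubstituted ring carbon (ortho to O1 and 7-OH, para to 5-OH), and water hydrolyses iminium salt 12 to the aldehyde, the low temperature and near-stoichiometric reagent sparing the enolizable ketone and the spiro ether.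

**Compound list**

1 | (+)-nopinone, (1R,5S)-6,6-dimethylbicyclo[3.1.1]heptan-2-one | O=C1CC[C@H]2C[C@@H]1C2(C)C | starting material
2 | diethyl (cyanomethyl)phosphonate | CCOP(=O)(CC#N)OCC | starting material
3 | (E)-2-[(1R,5S)-6,6-dimethylbicyclo[3.1.1]heptan-2-ylidene]acetonitrile (E drawn; E/Z mixture carried on) | N#C/C=C1\CC[C@H]2C[C@@H]1C2(C)C | intermediate
4 | N-(diisobutylaluminio) aldimine of 5 (aluminium aldiminate) | CC(C)C[Al](CC(C)C)N=C/C=C1\CC[C@H]2C[C@@H]1C2(C)C | intermediate
5 | (E)-2-[(1R,5S)-6,6-dimethylbicyclo[3.1.1]heptan-2-ylidene]acetaldehyde (E drawn; E/Z mixture carried on) | O=C/C=C1\CC[C@H]2C[C@@H]1C2(C)C | intermediate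
6 | phloroglucinol (benzene-1,3,5-triol) | Oc1cc(O)cc(O)c1 | starting material
7 | isovaleryl chloride (3-methylbutanoyl chloride) | CC(C)CC(Cl)=O | starting material
8 | 3-methyl-1-(2,4,6-trihydroxyphenyl)butan-1-one (isovalerylphloroglucinol) | CC(C)CC(=O)c1c(O)cc(O)cc1O | intermediate
9 | o-quinone methide, (6Z)-6-{(2E)-2-[(1R,5S)-6,6-dimethylbicyclo[3.1.1]heptan-2-ylidene]ethylidene}-3,5-dihydroxy-4-(3-methylbutanoyl)cyclohexa-2,4-dien-1-one | O=C1C=C(O)C(C(=O)CC(C)C)=C(O)/C1=C/C=C2\CC[C@H]3C[C@@H]2C3(C)C | intermediate
10 | 1-[(2R,1'R,5'S)-5,7-dihydroxy-6',6'-dimethylspiro[chromene-2,2'-bicyclo[3.1.1]heptan]-6-yl]-3-methylbutan-1-one (O1 on the pinane face opposite the gem-dimethyl bridge) | CC(C)CC(=O)c1c(O)cc2c(c1O)C=C[C@@]1(CC[C@H]3C[C@@H]1C3(C)C)O2 | intermediate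
11 | 1-[(2R,1'R,5'S)-5,7-dihydroxy-6',6'-dimethyl-3,4-dihydrospiro[chromene-2,2'-bicyclo[3.1.1]heptan]-6-yl]-3-methylbutan-1-one | CC(C)CC(=O)c1c(O)cc2c(c1O)CC[C@@]1(CC[C@H]3C[C@@H]1C3(C)C)O2 | intermediate
12 | C8 N,N-dimethyliminium chloride of 11 (aryl iminium chloride) | CC(C)CC(=O)c1c(O)c(C=[N+](C)C)c2c(c1O)CC[C@@]1(CC[C@H]3C[C@@H]1C3(C)C)O2.[Cl-] | intermediate
13 | euglobal G3, (2R,1'R,5'S)-5,7-dihydroxy-6',6'-dimethyl-6-(3-methylbutanoyl)-3,4-dihydrospiro[chromene-2,2'-bicyclo[3.1.1]heptane]-8-carbaldehyde | CC(C)CC(=O)c1c(O)c(C=O)c2c(c1O)CC[C@@]1(CC[C@H]3C[C@@H]1C3(C)C)O2 | target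

**Summary and risks**

Total step count: 6. Longest linear sequence: 5 steps (steps 1, 2, 4, 5 and 6; 1 → 3 → 5 → 10 → 11 → 13).

Steps most likely to fail:

Step 4 (key step). The pyran ring may close through a hydroxyl ortho to the isovaleryl group instead of the para one, or a second enal may annulate at C8, so that the wanted 6-acyl chromene becomes the minor component. The fallback sets out from 5 and rejoins the route at 13; it fixes the regiochemistry by the substitution pattern of the phenol instead of by hydrogen bonding. Enal 5 is condensed with purchased 2-hydroxy-4,6-dimethoxybenzaldehyde F1 (PhB(OH)2, propionic acid, toluene, reflux with water removal). Its single free hydroxyl lies next to the formyl group and is the only oxygen able to close the ring, so the same condensation/oxa-6π sequence should give the 8-formyl-5,7-dimethoxy spirochromene F2. Hydrogenation (H2, Pd/C, EtOAc, stopped after one equivalent) gives the chroman F3. Friedel–Crafts acylation with 7 (SnCl4, CH2Cl2, −20 → 0 °C) at C6, the only free ring position, gives the 6-isovaleryl-8-formyl dimethyl ether F4. BCl3 (CH2Cl2, −78 → 0 °C) then cleaves both methyl ethers, each chelation-activated by an ortho carbonyl group, to deliver 13.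

Step 6. The chloroiminium reagent may also attack the enolizable α-methylene of the 2-hydroxyaryl ketone and lead on to chromone-type ring closure, or the acid set free may ionize the tertiary spiro ether. The fallback sets out from 11 and rejoins at 13. It replaces the acidic iminium electrophile by a basic, chelation-directed formylation: MgCl2, Et3N, paraformaldehyde, MeCN, reflux. The magnesium phenoxide of the 7-hydroxyl adds through its ortho carbon C8 to formaldehyde, and the benzylic alkoxide is oxidized in the flask by hydride transfer to a second formaldehyde. This fallback isolates no further compound, F0.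

Step 2. The aldiminate may be reduced further to the allylic amine, hydride may be delivered in a conjugate sense, or the exocyclic double bond may migrate into the ring during acidic hydrolysis of the imine. The fallback sets out from 1 and rejoins at 5; it replaces the partial reduction by a full reduction followed by a mild oxidation. Olefination of 1 with triethyl phosphonoacetate (NaH, THF) gives ethyl (E)-2-[(1R,5S)-6,6-dimethylbicyclo[3.1.1]heptan-2-ylidene]acetate F5. iBu2AlH (2.2 equiv, CH2Cl2, −78 °C) reduces it to the allylic alcohol (E)-2-[(1R,5S)-6,6-dimethylbicyclo[3.1.1]heptan-2-ylidene]ethanol F6, and MnO2 (CH2Cl2, rt) oxidizes this to 5 under neutral conditions.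

Further compounds
F1 | step 4 | 2-hydroxy-4,6-dimethoxybenzaldehyde (purchased) | COc1cc(O)c(C=O)c(OC)c1
F2 | step 4 | (2R,1'R,5'S)-5,7-dimethoxy-6',6'-dimethylspiro[chromene-2,2'-bicyclo[3.1.1]heptane]-8-carbaldehyde | COc1cc(OC)c(C=O)c2c1C=C[C@@]1(CC[C@H]3C[C@@H]1C3(C)C)O2
F3 | step 4 | (2R,1'R,5'S)-5,7-dimethoxy-6',6'-dimethyl-3,4-dihydrospiro[chromene-2,2'-bicyclo[3.1.1]heptane]-8-carbaldehyde | COc1cc(OC)c(C=O)c2c1CC[C@@]1(CC[C@H]3C[C@@H]1C3(C)C)O2
F4 | step 4 | (2R,1'R,5'S)-5,7-dimethoxy-6',6'-dimethyl-6-(3-methylbutanoyl)-3,4-dihydrospiro[chromene-2,2'-bicyclo[3.1.1]heptane]-8-carbaldehyde | CC(C)CC(=O)c1c(OC)c(C=O)c2c(c1OC)CC[C@@]1(CC[C@H]3C[C@@H]1C3(C)C)O2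
F0 | step 6 | none | none
F5 | step 2 | ethyl (E)-2-[(1R,5S)-6,6-dimethylbicyclo[3.1.1]heptan-2-ylidene]acetate | CCOC(=O)/C=C1\CC[C@H]2C[C@@H]1C2(C)C
F6 | step 2 | (E)-2-[(1R,5S)-6,6-dimethylbicyclo[3.1.1]heptan-2-ylidene]ethanol | OC/C=C1\CC[C@H]2C[C@@H]1C2(C)C
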